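Locants: fragment A is the tetralone with C1–C8a (ketone C1, carbinol C4, phenol C5, methyl on C7). Fragment B has primed locants (ketone C1', carbinol C4', methyl on C6', phenol C8') and is bonded to C3 through C7'. "ArB" means the protected fragment B aryl group bonded through C7': (4'R)-4'-[(tert-butyldimethylsilyl)oxy]-8'-(methoxymethoxy)-6'-methyl-3',4'-dihydro-2'H-spiro[1,3-dioxolane-2,1'-naphthalen]-7'-yl.

## The problem

The target joins two 4-hydroxy-1-tetralones: C3 of fragment A is bonded to the arene carbon C7' of fragment B. This C3–C7' bond runs from an sp3 carbon to an arene carbon flanked by the C8' oxygen and the C6' methyl group, and it lies next to the C4 carbinol. It is therefore too crowded for a late cross-coupling and is better in place before ring A is closed. There are three stereocentres. C3 (R) and C4 (S) are neighbours, with aryl and hydroxyl cis on ring A, so both can come from one ordered transition state. C4' (R) lies across the arene and can neither control them nor be controlled by them. Two independent sources of absolute configuration are needed, but once C4' is fixed an error at C3/C4 gives a diastereomer, which can be separated. Both rings are 4-hydroxy-1-tetralones, which lose water to naphthols in strong acid or base. The C4 carbinol sits next to the C5 phenol and ionises to an ortho-quinone methide in acid, all carbinols are benzylic and open to hydrogenolysis, and both ketones must be kept from organometallic reagents. Ring B makes the key step possible: C1', C2' and C3' are a ketone with its α- and β-carbons on C8a', which is what a 1-arylcyclopropanol gives on ring-opening, and C4' is a benzylic carbinol on the neighbouring C4a', a former aldehyde. Both benzene rings carry oxygen, methyl and carbon in the same 1,3,5-pattern with one more carbon between the oxygen and the third substituent, which points to one phenol, 1, as the source of both.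

## Retrosynthesis

**Unmasking.** The target 34 comes from its C5 benzyl ether 33 by hydrogenolysis, and 33 from the fully protected 32 by one aqueous acid treatment. No C–C bond is cut. The order follows the weak point at C4/C5: acid is used while the C5 oxygen is still benzylated, and the neutral step comes last. The forward steps must spare the two 4-hydroxytetralones.

**C1–C8a.** Ring A is opened at the aryl ketone bond, leading to the bromo lactone 29. An aryllithium at C8a attacks the lactone carbonyl C1 and the ring oxygen is released as the C4 hydroxyl (Parham cyclisation). A Friedel–Crafts closure is ruled out because C8a is meta to the C5 oxygen, and a Heck closure onto an alkene would prefer the five-membered ring. The precursor lacks the ring and the ketone but keeps both stereocentres untouched. The forward step needs bromine–lithium exchange to outrun attack of the base on the lactone.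

**Lactone to vinyl.** Lactone 29 is the oxidised form of the 1,4-diol 27, which comes from the terminal alkene of the homoallylic alcohol 25. This replaces C1 at the acid level by a vinyl group, the group an allylmetal addition leaves behind, at the cost of two routine steps. The forward steps need anti-Markovnikov hydroboration and oxidation of a primary alcohol beside a hindered secondary one.

**C3–C4.** Cutting between the two stereocentres of 25 gives the (E)-allylboronate 20, which carries all of fragment B, and the bromo aldehyde 23. The neighbouring cut at C3–C7' would be an aryl–alkyl coupling at a secondary carbon between two ortho-substituted arenes. The chosen cut makes the crowded C3–C7' bond while it is still part of a styrene, and forms both stereocentres in one closed transition state: E geometry gives the anti adduct, which is cis on ring A. The two precursors are arenes of similar size, so the route becomes convergent. The forward reaction must join two hindered partners with anti selectivity and with catalyst control of the aldehyde face. The diastereomer from the other face can be removed by chromatography.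

**Fragment A arene.** The aldehyde carbon of 23 (C4) lies between bromine and oxygen, the most acidic position of the benzyl ether 21. So 23 is cut to 21 and DMF 8, and 21 to the phenol 1. The only demand is that the aryllithium 22 be kept cold.

**Allylboronate.** Boronate 20 comes from the allylic carbonate 19 by an SN2' borylation, which brings the double bond into conjugation and sets E geometry. Carbonate 19 comes from the aldehyde 16, vinylmagnesium bromide 17 and methyl chloroformate 3, and 16 from the arene 14 and 8. C7' is the only free position ortho to the MOM ether, so directed lithiation selects it, whereas electrophilic substitution would prefer C5'. The forward step must lithiate a flanked position without touching the benzylic C4'–H.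

**Protection.** Arene 14 is the ethylene ketal of the silyl ether 13, made from the hydroxy ketone 12. The ketal is needed because two aryllithiums and a Grignard reagent follow, and the silyl ether because the carbonate step would acylate a free C4' hydroxyl.

**C3'–C4' (key disconnection).** Ring B of 12 is opened between the carbinol carbon and its neighbour, with C1', C2' and C3' folded back into a cyclopropanol. The precursor is the hydroxy aldehyde 10, and the zinc homoenolate 11 links the two. Cutting at C1'–C8a' or C4'–C4a' would need a separate asymmetric step for C4'. This cut makes the ring and the stereocentre together and needs no redox adjustment. The precursor is an achiral benzaldehyde. The forward reaction must open the zinc cyclopropoxide, add C3' to the aldehyde in preference to ethyl transfer or attack through C2', and control the face through a chiral aminoalkoxide on zinc. This last point has no precedent.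

**Cyclopropanol aldehyde.** The aldehyde carbon of 10 is removed to give 8 and the aryl bromide 7. The cyclopropane of 7 is cut to the ester 5 and ethylmagnesium bromide 6 (Kulinkovich reaction). The ester carbon is removed from the position between bromine and the MOM ether of 2 (reagent 3), and 2 is the MOM ether of 1. Bromine marks C4a' until the cyclopropanol is in place, so no aldehyde has to be carried through the Grignard step. The forward steps need a Kulinkovich reaction on a 2,6-disubstituted benzoate and halogen–lithium exchange beside a lithium cyclopropoxide (aryllithium 4, dianion 9).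

## Roads not taken

Alternative 1: The benzene ring of fragment B is cut at C4a'–C8a' and C7'–C8'. It is stored as a 2,4,5-trisubstituted furan that carries ring A on its C7' carbon and a four-carbon tether ending in a terminal alkyne (A1). Ph3PAuNTf2 (monovalent gold) would activate the alkyne, the furan would add, and the arene oxide would open to the phenol A2. This closes the benzene ring and the carbocycle of fragment B together and leaves the C8' oxygen free.
- Merits: the crowded C3–C7' bond is made at a furan α-carbon, no metalation of a crowded arene is needed, and the C8' phenol needs no protecting group.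
- Weak points: the tether closes a six-membered carbocycle, slower than the three-atom tethers on which this reaction is reliable. The alkyne bears a propargylic ketal and the furan a furfurylic silyl ether at C4', and a cationic gold catalyst can ionise both. The arene oxide can open to the regioisomeric phenol. A1 must already hold all three stereocentres, so C4' needs its own asymmetric step and ring A must be built on a furan.
- Comparison: in convergence and in freedom from aryllithium chemistry late in the route, alternative 1 is the better plan. The chosen plan sets against this that both arenes come from one phenol, that the ring B closure creates C4' in the same step, and that its one unprecedented step has a substrate of five steps, whereas A1 has no short supply.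

Alternative 2: The benzene ring of fragment B is cut at C4a'–C5' and C8'–C8a'. Carbons C5'–C8' come from the vinylketene silyl acetal A4, and the carbocycle with C4' from the chiral-pool (R)-2-bromo enone A3. The CH2 terminus of A4 bonds to C4a' and the acetal carbon to C8a', and loss of HBr and MeOSiMe3 aromatises the adduct to the chelated phenol A5.
- Merits: C4' comes from the chiral pool, so no unproven asymmetric step is needed. In this respect alternative 2 is safer than the chosen plan. The bromine and the acetal fix the regiochemistry.
- Weak points: A3 needs a long degradation sequence. A3 and the cycloadduct are γ-silyloxy enones that can lose silanol under the conditions that remove HBr, which would give a phenol or a naphthol. Everything after C4' is unchanged, since A5 is one O-alkylation away from 13.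
- Comparison: alternative 2 replaces steps 1–6 by a longer but stereochemically certain sequence. The chosen plan offers a shorter sequence to 13 from the phenol that also supplies ring A, and a resolution route to 12 if step 5 fails.

Alternative 3: Ring A is cut at C2–C3. The precursor is the trans epoxide A6, with an allyl ether on C8' and an acetyl group on the ring A arene. Pd(PPh3)4 (zerovalent palladium) with an amine allyl acceptor and carbonate base would free the C8' phenoxide. The phenoxide opens the epoxide at C3 to an ortho-quinone methide with the C4 alkoxide in place, and the acetyl enolate adds to C3 (6-exo-trig) to give A7.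
- Merits: the ring A ketone comes from an acetyl group, so no aryllithium or lactone is needed, and C3 is set within the ring under the influence of C4.
- Weak points: A6 is the epoxide of a stilbene with four ortho substituents, for which neither the olefination nor an asymmetric epoxidation is reliable. Carbonate is a weak base for a methyl ketone. The C4 alkoxide or the amine can add back to C3. Which face of C3 the enolate takes, and so cis or trans, cannot be predicted.
- Comparison: alternative 3 is better in the ring A closure. The chosen plan sets C3 and C4 together through a transition state whose relative sense is understood (E gives anti) and whose absolute sense can be corrected by chromatography, while alternative 3 rests the relative configuration on an untested closure.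

Key step: step 5

Assumptions:
- The sense of induction of DAIB and of TRIP is carried over from intermolecular additions to aryl aldehydes. If either is reversed for these substrates, the antipodal ligand is used and the route is otherwise unchanged.
- Compound 10 rests mainly as its five-membered cyclic hemiacetal (ring–chain tautomer). It is listed as the open hydroxy aldehyde, the form that reacts.
- Compound 1 is taken to be commercially available.

## Steps

Step 1
Reactants: 1 3-bromo-5-methylphenol
Product: 2 1-bromo-3-(methoxymethoxy)-5-methylbenzene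
Conditions: MOMCl, iPr2NEt, CH2Cl2, 0 °C → rt
Reagents that add atoms: chloromethyl methyl ether, COCCl
Why: O-Alkylation of the phenol (MOM ether formation); the MOM group is chosen because it later directs both lithiations on this arene.

Step 2
Reactants: 2 1-bromo-3-(methoxymethoxy)-5-methylbenzene; 3 methyl chloroformate
Product: 5 methyl 2-bromo-6-(methoxymethoxy)-4-methylbenzoate, via aryllithium 4 (not isolated)
Conditions: LDA, THF, −78 °C; ClCO2Me, −78 °C → rt
Reagents that add atoms: methyl chloroformate 3, COC(=O)Cl
Why: Directed ortho-metalation: LDA removes the proton flanked by Br and OMOM, the most acidic site, the aryllithium is kept at −78 °C to avoid loss of LiBr, and acylation by the chloroformate installs C1'.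

Step 3
Reactants: 5 methyl 2-bromo-6-(methoxymethoxy)-4-methylbenzoate; 6 ethylmagnesium bromide
Product: 7 1-[2-bromo-6-(methoxymethoxy)-4-methylphenyl]cyclopropan-1-ol
Conditions: EtMgBr (3 equiv, slow addition), Ti(OiPr)4 (0.3 equiv), THF, 0 °C → rt; aq. NH4Cl
Reagents that add atoms: ethylmagnesium bromide 6, CC[Mg]Br
Why: Kulinkovich cyclopropanation: the titanacyclopropane formed from EtMgBr and Ti(OiPr)4 acts as a 1,2-dicarbanion on the ester and supplies C2' and C3'; aryl bromides and MOM ethers are tolerated, and slow addition keeps direct Grignard attack on the ester low.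

Step 4
Reactants: 7 1-[2-bromo-6-(methoxymethoxy)-4-methylphenyl]cyclopropan-1-ol; 8 N,N-dimethylformamide
Product: 10 2-(1-hydroxycyclopropyl)-3-(methoxymethoxy)-5-methylbenzaldehyde, via dilithio species 9 (not isolated)
Conditions: n-BuLi (2.2 equiv), THF, −78 °C; DMF, −78 → 0 °C; aq. NH4Cl
Reagents that add atoms: N,N-dimethylformamide 8, CN(C)C=O
Why: Deprotonation of the alcohol and bromine–lithium exchange, then formylation with DMF, install C4'; lithium cyclopropoxides do not ring-open at −78 °C, and the product rests as its lactol tautomer.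

Step 5
Reactants: 10 2-(1-hydroxycyclopropyl)-3-(methoxymethoxy)-5-methylbenzaldehyde
Product: 12 (R)-4-hydroxy-8-(methoxymethoxy)-6-methyl-3,4-dihydronaphthalen-1(2H)-one, via zinc homoenolate 11 (not isolated)
Conditions: ZnEt2 (20 mol %), (+)-DAIB [(2R)-3-exo-(dimethylamino)isoborneol] (24 mol %), toluene/THF, 0 → 40 °C; aq. NH4Cl
Reagents that add atoms: none
Why: Proposed new method: ZnEt2 and (+)-DAIB form the ethylzinc aminoalkoxide, whose ethyl group is lost as ethane to the hydroxyl of 10, so zinc carries only the chiral ligand and the cyclopropoxide of the open form of 10; strain-driven opening of the C1'–C3' bond gives the β-zincio ketone 11 (zinc held by the new C1' carbonyl), its C3'–Zn bond adds to the neighbouring aldehyde, and the C4' zinc alkoxide exchanges with fresh 10 to turn the catalyst over. The closest known reaction types are the amino-alcohol–zinc-catalysed opening of cyclopropanols to zinc homoenolates that add to enones, the homoaldol addition of zinc and titanium homoenolates to aldehydes, and the DAIB-catalysed addition of dialkylzincs to aryl aldehydes; none has been run as an enantioselective ring closure. The ring closes 6-exo-trig (C3' onto the exocyclic C4'=O) and gives the six-membered carbocycle of fragment B at the final oxidation levels. The C4' configuration is controlled by the aminoalkoxide on zinc, which must send C3' to the Re face of the aldehyde; the (+)-ligand is chosen because its antipode sends alkyl groups to the Si face of aryl aldehydes. Chemoselectivity is needed against ethyl transfer and against attack through C2': the first is secured by the substoichiometric zinc, so that no Zn–Et bond outlasts protonolysis while the aldehyde is still masked as the lactol, and the second by ring size, since closure of the enolised homoenolate through C2' would be a disfavoured 5-(enolendo)-exo-trig process. Protonation of 11 to the ethyl ketone is the remaining leak and is limited by the aprotic medium.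

Step 6
Reactants: 12 (R)-4-hydroxy-8-(methoxymethoxy)-6-methyl-3,4-dihydronaphthalen-1(2H)-one
Product: 13 (R)-4-[(tert-butyldimethylsilyl)oxy]-8-(methoxymethoxy)-6-methyl-3,4-dihydronaphthalen-1(2H)-one
Conditions: TBSCl, imidazole, DMF, rt
Reagents that add atoms: tert-butyldimethylsilyl chloride, CC(C)(C)[Si](C)(C)Cl
Why: Silyl ether formation at the secondary benzylic alcohol; C4' is not touched.

Step 7
Reactants: 13 (R)-4-[(tert-butyldimethylsilyl)oxy]-8-(methoxymethoxy)-6-methyl-3,4-dihydronaphthalen-1(2H)-one
Product: 14 (4'R)-4'-[(tert-butyldimethylsilyl)oxy]-8'-(methoxymethoxy)-6'-methyl-3',4'-dihydro-2'H-spiro[1,3-dioxolane-2,1'-naphthalene]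
Conditions: (TMSOCH2)2, TMSOTf (cat.), CH2Cl2, −78 → −20 °C
Reagents that add atoms: 1,2-bis(trimethylsilyloxy)ethane, C[Si](C)(C)OCCO[Si](C)(C)C
Why: Ketalisation by acetal exchange with the bis-silyl ether of ethylene glycol under TMSOTf catalysis, run cold and without protic acid so that the benzylic silyl ether, the MOM ether and the 4-oxygenated tetralone survive; the dioxolane masks C1' against the organometallic reagents that follow.

Step 8
Reactants: 14 (4'R)-4'-[(tert-butyldimethylsilyl)oxy]-8'-(methoxymethoxy)-6'-methyl-3',4'-dihydro-2'H-spiro[1,3-dioxolane-2,1'-naphthalene]; 8 N,N-dimethylformamide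
Product: 16 ArB-carbaldehyde (formyl group on C7'), via aryllithium 15 (not isolated)
Conditions: n-BuLi, TMEDA, Et2O, −78 → 0 °C; DMF, −78 °C → rt
Reagents that add atoms: N,N-dimethylformamide 8, CN(C)C=O
Why: Directed ortho-metalation: the MOM ether directs lithiation to C7', its only free ortho position, and DMF formylates the aryllithium; the dioxolane and the silyl ether are inert to the base at this temperature.

Step 9
Reactants: 16 ArB-carbaldehyde; 17 vinylmagnesium bromide; 3 methyl chloroformate
Product: 19 methyl 1-(ArB)prop-2-en-1-yl carbonate (both configurations at the carbinol carbon), via magnesium alkoxide 18 (not isolated)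
Conditions: CH2=CHMgBr, THF, −78 → 0 °C; ClCO2Me, 0 °C → rt
Reagents that add atoms: vinylmagnesium bromide 17, C=C[Mg]Br; methyl chloroformate 3, COC(=O)Cl
Why: 1,2-Addition of the Grignard reagent to the aldehyde and acylation of the magnesium alkoxide in the same pot give the allylic carbonate; the new carbinol centre needs no control because step 10 removes it.

Step 10
Reactants: 19 methyl 1-(ArB)prop-2-en-1-yl carbonate
Product: 20 2-[(E)-3-(ArB)prop-2-en-1-yl]-4,4,5,5-tetramethyl-1,3,2-dioxaborolane
Conditions: B2pin2, CuCl (10 mol %), Xantphos (10 mol %), KOtBu (15 mol %), THF, 0 °C → rt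
Reagents that add atoms: bis(pinacolato)diboron, CC1(C)OB(OC1(C)C)B1OC(C)(C)C(C)(C)O1
Why: Copper-catalysed γ-selective (SN2') borylation of an allylic carbonate: the boryl–copper species adds across the terminal alkene and β-elimination of the carbonate gives the linear allylboronate, with E geometry because the aryl group avoids allylic strain in the elimination.

Step 11
Reactants: 1 3-bromo-5-methylphenol
Product: 21 1-(benzyloxy)-3-bromo-5-methylbenzene
Conditions: BnBr, K2CO3, DMF, rt
Reagents that add atoms: benzyl bromide, BrCc1ccccc1
Why: Williamson ether synthesis; the benzyl ether is chosen for C5–O because neutral hydrogenolysis removes it at the end.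

Step 12
Reactants: 21 1-(benzyloxy)-3-bromo-5-methylbenzene; 8 N,N-dimethylformamide
Product: 23 2-(benzyloxy)-6-bromo-4-methylbenzaldehyde, via aryllithium 22 (not isolated)
Conditions: LDA, THF, −78 °C; DMF, −78 °C → rt
Reagents that add atoms: N,N-dimethylformamide 8, CN(C)C=O
Why: Directed ortho-metalation at the site flanked by Br and OBn, then formylation; LDA attacks neither the benzylic CH2 nor the C–Br bond at −78 °C, and the new carbon is C4.

Step 13
Reactants: 20 2-[(E)-3-(ArB)prop-2-en-1-yl]-4,4,5,5-tetramethyl-1,3,2-dioxaborolane; 23 2-(benzyloxy)-6-bromo-4-methylbenzaldehyde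
Product: 25 (1S,2R)-1-[2-(benzyloxy)-6-bromo-4-methylphenyl]-2-(ArB)but-3-en-1-ol, via pinacol borate ester 24 (not isolated)
Conditions: (S)-TRIP (10 mol %), 4 Å MS, toluene, −30 °C → rt; aq. NaHCO3
Reagents that add atoms: none
Why: Allylboration through a closed chair (Zimmerman–Traxler) transition state under chiral phosphoric acid catalysis: the (E)-boronate places ArB equatorial and gives the anti adduct, which is the cis 3-aryl-4-hydroxy arrangement of ring A; (S)-TRIP is chosen to deliver the allyl unit to the Si face of 23 (4S and hence 3R), by analogy with benzaldehydes, where the (R)-acid attacks the Re face. Because C4' is fixed, any adduct from the other face is a diastereomer and is removed by chromatography.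

Step 14
Reactants: 25 (1S,2R)-1-[2-(benzyloxy)-6-bromo-4-methylphenyl]-2-(ArB)but-3-en-1-ol
Product: 27 (3R,4S)-4-[2-(benzyloxy)-6-bromo-4-methylphenyl]-3-(ArB)butane-1,4-diol, via alkylborane 26 (not isolated)
Conditions: 9-BBN, THF, 0 °C → rt; NaOH, H2O2, 0 °C → rt
Reagents that add atoms: hydrogen peroxide, OO
Why: Anti-Markovnikov hydroboration of the monosubstituted alkene and oxidation of the C–B bond give the primary alcohol at C1; the aryl bromide, ketal and ethers are inert, and C3 and C4 are not touched.

Step 15
Reactants: 27 (3R,4S)-4-[2-(benzyloxy)-6-bromo-4-methylphenyl]-3-(ArB)butane-1,4-diol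
Product: 29 (4R,5S)-5-[2-(benzyloxy)-6-bromo-4-methylphenyl]-4-(ArB)oxolan-2-one, via lactol 28 (not isolated)
Conditions: TEMPO (20 mol %), PhI(OAc)2, CH2Cl2, rt
Reagents that add atoms: none
Why: Oxidative lactonisation of a 1,4-diol: the oxoammonium oxidant takes the primary alcohol in preference to the hindered secondary benzylic one, the aldehyde closes to the lactol with the C4 hydroxyl, and the lactol is oxidised to the trans-disubstituted γ-lactone.

Step 16
Reactants: 29 (4R,5S)-5-[2-(benzyloxy)-6-bromo-4-methylphenyl]-4-(ArB)oxolan-2-one
Product: 32 (3R,4S)-5-(benzyloxy)-4-hydroxy-7-methyl-3-(ArB)-3,4-dihydronaphthalen-1(2H)-one, via aryllithium 30 (not isolated), via bridged lithium hemiketal 31 (not isolated)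
Conditions: t-BuLi (2.1 equiv), THF/Et2O, −100 → −40 °C; aq. NH4Cl
Reagents that add atoms: none
Why: Parham cyclisation: bromine–lithium exchange at −100 °C is faster than attack of the base on the lactone, and the aryllithium at C8a adds to the lactone carbonyl C1 (6-exo-trig for the new ring) to give the bridged hemiketal alkoxide, which opens to the C1 ketone and the C4 alkoxide; no bond to C3 or C4 is broken, so the cis relationship is kept.

Step 17
Reactants: 32 (3R,4S)-5-(benzyloxy)-4-hydroxy-7-methyl-3-(ArB)-3,4-dihydronaphthalen-1(2H)-one
Product: 33 (3R,4S)-5-(benzyloxy)-4-hydroxy-3-[(5R)-1,5-dihydroxy-3-methyl-8-oxo-5,6,7,8-tetrahydronaphthalen-2-yl]-7-methyl-3,4-dihydronaphthalen-1(2H)-one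
Conditions: 2 M HCl (aq), THF, rt → 40 °C
Reagents that add atoms: water, O
Why: Acetal hydrolysis and desilylation remove the dioxolane, the silyl ether and the aryl MOM ether in one operation; it is run while C5–O is still benzylated, so that C4 is not yet an ortho-hydroxybenzyl alcohol, and without alcohol solvent to avoid benzylic ether formation.

Step 18
Reactants: 33 (3R,4S)-5-(benzyloxy)-4-hydroxy-3-[(5R)-1,5-dihydroxy-3-methyl-8-oxo-5,6,7,8-tetrahydronaphthalen-2-yl]-7-methyl-3,4-dihydronaphthalen-1(2H)-one
Product: 34 (3R,4S)-4,5-dihydroxy-3-[(5R)-1,5-dihydroxy-3-methyl-8-oxo-5,6,7,8-tetrahydronaphthalen-2-yl]-7-methyl-3,4-dihydronaphthalen-1(2H)-one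
Conditions: H2 (1 atm), 10% Pd/C, EtOAc, rt
Reagents that add atoms: none
Why: Hydrogenolysis of the aryl benzyl ether under neutral conditions; aryl benzyl ethers are cleaved faster than benzylic alcohols are hydrogenolysed or aryl ketones reduced, so the reaction is stopped after one equivalent of hydrogen.

## Compound list

1 | 3-bromo-5-methylphenol | Cc1cc(O)cc(Br)c1 | starting material
2 | 1-bromo-3-(methoxymethoxy)-5-methylbenzene | COCOc1cc(C)cc(Br)c1 | intermediate
3 | methyl chloroformate | COC(=O)Cl | starting material
4 | [2-bromo-6-(methoxymethoxy)-4-methylphenyl]lithium | [Li]c1c(Br)cc(C)cc1OCOC | intermediate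
5 | methyl 2-bromo-6-(methoxymethoxy)-4-methylbenzoate | COC(=O)c1c(Br)cc(C)cc1OCOC | intermediate
6 | ethylmagnesium bromide | CC[Mg]Br | starting material
7 | 1-[2-bromo-6-(methoxymethoxy)-4-methylphenyl]cyclopropan-1-ol | OC1(CC1)c1c(Br)cc(C)cc1OCOC | intermediate
8 | N,N-dimethylformamide | CN(C)C=O | starting material
9 | lithium 1-[2-lithio-6-(methoxymethoxy)-4-methylphenyl]cyclopropan-1-olate | [Li]OC1(CC1)c1c([Li])cc(C)cc1OCOC | intermediate
10 | 2-(1-hydroxycyclopropyl)-3-(methoxymethoxy)-5-methylbenzaldehyde (rests as its lactol tautomer) | O=Cc1cc(C)cc(OCOC)c1C1(O)CC1 | intermediate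
11 | zinc homoenolate: {3-[2-formyl-6-(methoxymethoxy)-4-methylphenyl]-3-oxopropyl}zinc alkoxide of (2R)-DAIB | C[C@]12CC[C@H](C1(C)C)[C@H](N(C)C)[C@@H]2O[Zn]CCC(=O)c1c(C=O)cc(C)cc1OCOC | intermediate
12 | (R)-4-hydroxy-8-(methoxymethoxy)-6-methyl-3,4-dihydronaphthalen-1(2H)-one | Cc1cc2c(c(OCOC)c1)C(=O)CC[C@H]2O | intermediate
13 | (R)-4-[(tert-butyldimethylsilyl)oxy]-8-(methoxymethoxy)-6-methyl-3,4-dihydronaphthalen-1(2H)-one | Cc1cc2c(c(OCOC)c1)C(=O)CC[C@H]2O[Si](C)(C)C(C)(C)C | intermediate
14 | (4'R)-4'-[(tert-butyldimethylsilyl)oxy]-8'-(methoxymethoxy)-6'-methyl-3',4'-dihydro-2'H-spiro[1,3-dioxolane-2,1'-naphthalene] (ArB–H) | Cc1cc2c(c(OCOC)c1)C1(OCCO1)CC[C@H]2O[Si](C)(C)C(C)(C)C | intermediate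
15 | ArB–Li (7'-lithio derivative of 14) | [Li]c1c(C)cc2c(c1OCOC)C1(OCCO1)CC[C@H]2O[Si](C)(C)C(C)(C)C | intermediate
16 | ArB–CHO (7'-carbaldehyde of 14) | O=Cc1c(C)cc2c(c1OCOC)C1(OCCO1)CC[C@H]2O[Si](C)(C)C(C)(C)C | intermediate
17 | vinylmagnesium bromide | C=C[Mg]Br | starting material
18 | bromomagnesium 1-(ArB)prop-2-en-1-olate | C=CC(O[Mg]Br)c1c(C)cc2c(c1OCOC)C1(OCCO1)CC[C@H]2O[Si](C)(C)C(C)(C)C | intermediate
19 | methyl 1-(ArB)prop-2-en-1-yl carbonate (both configurations at the carbinol carbon) | C=CC(OC(=O)OC)c1c(C)cc2c(c1OCOC)C1(OCCO1)CC[C@H]2O[Si](C)(C)C(C)(C)C | intermediate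
20 | 2-[(E)-3-(ArB)prop-2-en-1-yl]-4,4,5,5-tetramethyl-1,3,2-dioxaborolane | CC1(C)OB(C/C=C/c2c(C)cc3c(c2OCOC)C4(OCCO4)CC[C@H]3O[Si](C)(C)C(C)(C)C)OC1(C)C | intermediate
21 | 1-(benzyloxy)-3-bromo-5-methylbenzene | Cc1cc(Br)cc(OCc2ccccc2)c1 | intermediate
22 | [2-(benzyloxy)-6-bromo-4-methylphenyl]lithium | [Li]c1c(Br)cc(C)cc1OCc1ccccc1 | intermediate
23 | 2-(benzyloxy)-6-bromo-4-methylbenzaldehyde | O=Cc1c(Br)cc(C)cc1OCc1ccccc1 | intermediate
24 | pinacol borate ester of 25 (O–Bpin on C4) | C=C[C@H](c1c(C)cc2c(c1OCOC)C1(OCCO1)CC[C@H]2O[Si](C)(C)C(C)(C)C)[C@H](OB1OC(C)(C)C(C)(C)O1)c1c(Br)cc(C)cc1OCc1ccccc1 | intermediate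
25 | (1S,2R)-1-[2-(benzyloxy)-6-bromo-4-methylphenyl]-2-(ArB)but-3-en-1-ol | C=C[C@H](c1c(C)cc2c(c1OCOC)C1(OCCO1)CC[C@H]2O[Si](C)(C)C(C)(C)C)[C@H](O)c1c(Br)cc(C)cc1OCc1ccccc1 | intermediate
26 | B-alkyl-9-borabicyclo[3.3.1]nonane from 25 (boron on C1) | B1(CC[C@H](c3c(C)cc4c(c3OCOC)C3(OCCO3)CC[C@H]4O[Si](C)(C)C(C)(C)C)[C@H](O)c3c(Br)cc(C)cc3OCc3ccccc3)C2CCCC1CCC2 | intermediate
27 | (3R,4S)-4-[2-(benzyloxy)-6-bromo-4-methylphenyl]-3-(ArB)butane-1,4-diol | OCC[C@H](c1c(C)cc2c(c1OCOC)C1(OCCO1)CC[C@H]2O[Si](C)(C)C(C)(C)C)[C@H](O)c1c(Br)cc(C)cc1OCc1ccccc1 | intermediate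
28 | (4R,5S)-5-[2-(benzyloxy)-6-bromo-4-methylphenyl]-4-(ArB)oxolan-2-ol (lactol, both anomers) | OC1C[C@H](c3c(C)cc4c(c3OCOC)C3(OCCO3)CC[C@H]4O[Si](C)(C)C(C)(C)C)[C@@H](c3c(Br)cc(C)cc3OCc3ccccc3)O1 | intermediate
29 | (4R,5S)-5-[2-(benzyloxy)-6-bromo-4-methylphenyl]-4-(ArB)oxolan-2-one | O=C1C[C@H](c3c(C)cc4c(c3OCOC)C3(OCCO3)CC[C@H]4O[Si](C)(C)C(C)(C)C)[C@@H](c3c(Br)cc(C)cc3OCc3ccccc3)O1 | intermediate
30 | aryllithium from 29 (lithium on C8a) | O=C1C[C@H](c3c(C)cc4c(c3OCOC)C3(OCCO3)CC[C@H]4O[Si](C)(C)C(C)(C)C)[C@@H](c3c([Li])cc(C)cc3OCc3ccccc3)O1 | intermediate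
31 | lithium 5-(benzyloxy)-7-methyl-3-(ArB)-1,4-epoxy-1,2,3,4-tetrahydronaphthalen-1-olate (ArB syn to the oxygen bridge) | [Li]O[C@]12C[C@H](c5c(C)cc6c(c5OCOC)C5(OCCO5)CC[C@H]6O[Si](C)(C)C(C)(C)C)[C@H](O1)c3c(OCc4ccccc4)cc(C)cc32 | intermediate
32 | (3R,4S)-5-(benzyloxy)-4-hydroxy-7-methyl-3-(ArB)-3,4-dihydronaphthalen-1(2H)-one | Cc1cc(OCc5ccccc5)c2c(c1)C(=O)C[C@H](c1c(C)cc3c(c1OCOC)C1(OCCO1)CC[C@H]3O[Si](C)(C)C(C)(C)C)[C@@H]2O | intermediate
33 | (3R,4S)-5-(benzyloxy)-4-hydroxy-3-[(5R)-1,5-dihydroxy-3-methyl-8-oxo-5,6,7,8-tetrahydronaphthalen-2-yl]-7-methyl-3,4-dihydronaphthalen-1(2H)-one | Cc1cc(OCc5ccccc5)c2c(c1)C(=O)C[C@H](c1c(C)cc3c(c1O)C(=O)CC[C@H]3O)[C@@H]2O | intermediate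
34 | (3R,4S)-4,5-dihydroxy-3-[(5R)-1,5-dihydroxy-3-methyl-8-oxo-5,6,7,8-tetrahydronaphthalen-2-yl]-7-methyl-3,4-dihydronaphthalen-1(2H)-one | Cc1cc(O)c2c(c1)C(=O)C[C@H](c1c(C)cc3c(c1O)C(=O)CC[C@H]3O)[C@@H]2O | target

## Step count and risks

Total: 18 steps. Longest linear sequence: 16 steps (steps 1–10 and 13–18, from 1 to 34). Steps 11 and 12 form the second branch.

**Step 5 (key step, proposed new method).** The alkylzinc aminoalkoxide 11 may be too weak a nucleophile, so that protonation to the ring-opened ethyl ketone or hydride transfer between zinc alkoxides and the aldehyde takes over. The tether may also override the ligand and give poor facial selectivity. The fallback uses known reactions and leaves the homoenolate aside. It sets out from 2. Compound 2 is lithiated as in step 2 and the aryllithium is acylated with γ-butyrolactone to give 1-[2-bromo-6-(methoxymethoxy)-4-methylphenyl]-4-hydroxybutan-1-one F1. Dess–Martin oxidation gives 4-[2-bromo-6-(methoxymethoxy)-4-methylphenyl]-4-oxobutanal F2. An intramolecular Nozaki–Hiyama–Kishi reaction (CrCl2, catalytic NiCl2, DMF), which adds the aryl–chromium bond to the aldehyde and spares the ketone, closes the C4a'–C4' bond to racemic 4-hydroxy-8-(methoxymethoxy)-6-methyl-3,4-dihydronaphthalen-1(2H)-one F3. Lipase-catalysed acylation with vinyl acetate, which for cyclic benzylic carbinols takes the R enantiomer, gives (1R)-5-(methoxymethoxy)-7-methyl-4-oxo-1,2,3,4-tetrahydronaphthalen-1-yl acetate F4 and leaves (S)-4-hydroxy-8-(methoxymethoxy)-6-methyl-3,4-dihydronaphthalen-1(2H)-one F5, which is set aside. Methanolysis of the acetate (K2CO3, MeOH) returns to the route at 12.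

**Step 3.** Insertion of the twisted 2,6-disubstituted ester into the titanacyclopropane may be slow, so that reduction or direct Grignard addition competes. Fallback: 2 is lithiated as in step 2, transmetalated with MgBr2·OEt2 and added to cyclopropanone released in the flask from 1-(phenylsulfonyl)cyclopropan-1-ol and one equivalent of MeMgBr. This joins the route at 7 without any compound outside the list (F0).

**Step 8.** Deprotonation at the benzylic C4'–H with migration of silicon from oxygen to carbon may compete with the slow lithiation of the flanked C7' position. Fallback, from 14: fluoride (TBAF) removes the silyl group to give (4'R)-8'-(methoxymethoxy)-6'-methyl-3',4'-dihydro-2'H-spiro[1,3-dioxolane-2,1'-naphthalen]-4'-ol F6. Its lithium alkoxide protects its own α-C–H, and lithiation with excess n-BuLi/TMEDA followed by DMF gives the 7'-carbaldehyde of that alcohol F7. Silylation (TBSCl, imidazole) returns to 16.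

**Step 13.** Two ortho,ortho'-disubstituted partners may react too slowly under acid catalysis, and the catalyst may give low or reversed facial selectivity. Fallback, from 20: n-BuLi followed by trifluoroacetic anhydride converts the pinacol boronate into the far more reactive B-butyl borinic ester F8 (not isolated). This adds to 23 at −78 °C without catalyst, with the same anti selectivity but on both faces. The two anti adducts, 25 and its (1R,2S,4'R) diastereomer F9, are separated by chromatography, and the route continues from 25.

**Step 16.** Proton transfer from the lactone α-CH2 (C2) to the aryllithium, or strain on the way to the bridged tetrahedral intermediate, may give debrominated lactone in place of ring closure. Fallback, from 29: aminolysis with MeNHOMe·HCl/i-PrMgCl opens the lactone to the hydroxy Weinreb amide (3R,4S)-4-[2-(benzyloxy)-6-bromo-4-methylphenyl]-4-hydroxy-N-methoxy-N-methyl-3-(ArB)butanamide F10. Silylation (TESOTf, 2,6-lutidine) gives its C4 triethylsilyl ether F11. Parham cyclisation onto the amide (t-BuLi, −78 °C), a well-used closure for 1-tetralones, gives the C4 triethylsilyl ether of 32 F12. The conditions of step 17 remove this silyl group with the others, so the route is rejoined at 33.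

## Further compounds

F1 | step 5 | 1-[2-bromo-6-(methoxymethoxy)-4-methylphenyl]-4-hydroxybutan-1-one | OCCCC(=O)c1c(Br)cc(C)cc1OCOC
F2 | step 5 | 4-[2-bromo-6-(methoxymethoxy)-4-methylphenyl]-4-oxobutanal | O=CCCC(=O)c1c(Br)cc(C)cc1OCOC
F3 | step 5 | rac-4-hydroxy-8-(methoxymethoxy)-6-methyl-3,4-dihydronaphthalen-1(2H)-one | Cc1cc2c(c(OCOC)c1)C(=O)CCC2O
F4 | step 5 | (1R)-5-(methoxymethoxy)-7-methyl-4-oxo-1,2,3,4-tetrahydronaphthalen-1-yl acetate | Cc1cc2c(c(OCOC)c1)C(=O)CC[C@H]2OC(C)=O
F5 | step 5 | (S)-4-hydroxy-8-(methoxymethoxy)-6-methyl-3,4-dihydronaphthalen-1(2H)-one | Cc1cc2c(c(OCOC)c1)C(=O)CC[C@@H]2O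
F0 | step 3 | none | none
F6 | step 8 | (4'R)-8'-(methoxymethoxy)-6'-methyl-3',4'-dihydro-2'H-spiro[1,3-dioxolane-2,1'-naphthalen]-4'-ol | Cc1cc2c(c(OCOC)c1)C1(OCCO1)CC[C@H]2O
F7 | step 8 | (4'R)-4'-hydroxy-8'-(methoxymethoxy)-6'-methyl-3',4'-dihydro-2'H-spiro[1,3-dioxolane-2,1'-naphthalene]-7'-carbaldehyde | O=Cc1c(C)cc2c(c1OCOC)C1(OCCO1)CC[C@H]2O
F8 | step 13 | 2,3-dimethyl-3-{[butyl((E)-3-(ArB)prop-2-en-1-yl)boranyl]oxy}butan-2-yl trifluoroacetate | CCCCB(C/C=C/c1c(C)cc2c(c1OCOC)C1(OCCO1)CC[C@H]2O[Si](C)(C)C(C)(C)C)OC(C)(C)C(C)(C)OC(=O)C(F)(F)F
F9 | step 13 | (1R,2S)-1-[2-(benzyloxy)-6-bromo-4-methylphenyl]-2-(ArB)but-3-en-1-ol | C=C[C@@H](c1c(C)cc2c(c1OCOC)C1(OCCO1)CC[C@H]2O[Si](C)(C)C(C)(C)C)[C@@H](O)c1c(Br)cc(C)cc1OCc1ccccc1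
F10 | step 16 | (3R,4S)-4-[2-(benzyloxy)-6-bromo-4-methylphenyl]-4-hydroxy-N-methoxy-N-methyl-3-(ArB)butanamide | CON(C)C(=O)C[C@H](c1c(C)cc2c(c1OCOC)C1(OCCO1)CC[C@H]2O[Si](C)(C)C(C)(C)C)[C@H](O)c1c(Br)cc(C)cc1OCc1ccccc1
F11 | step 16 | (3R,4S)-4-[2-(benzyloxy)-6-bromo-4-methylphenyl]-N-methoxy-N-methyl-3-(ArB)-4-[(triethylsilyl)oxy]butanamide | CON(C)C(=O)C[C@H](c1c(C)cc2c(c1OCOC)C1(OCCO1)CC[C@H]2O[Si](C)(C)C(C)(C)C)[C@H](O[Si](CC)(CC)CC)c1c(Br)cc(C)cc1OCc1ccccc1
F12 | step 16 | (3R,4S)-5-(benzyloxy)-7-methyl-3-(ArB)-4-[(triethylsilyl)oxy]-3,4-dihydronaphthalen-1(2H)-one | Cc1cc(OCc5ccccc5)c2c(c1)C(=O)C[C@H](c1c(C)cc3c(c1OCOC)C1(OCCO1)CC[C@H]3O[Si](C)(C)C(C)(C)C)[C@@H]2O[Si](CC)(CC)CC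
A1 | alternative 1 | furan–yne: 2-[(1R)-1-(TBS-oxy)-3-(2-ethynyl-1,3-dioxolan-2-yl)propyl]-4-methylfuran bonded through its C5 to C3 of (3,4-cis)-5-(benzyloxy)-4-(TBS-oxy)-7-methyl-1-tetralone, configured as in A2 | C#CC1(OCCO1)CC[C@@H](O[Si](C)(C)C(C)(C)C)c1cc(C)c(o1)[C@H]1CC(=O)c2cc(C)cc(OCc3ccccc3)c2[C@H]1O[Si](C)(C)C(C)(C)C
A2 | alternative 1 | target with free C8' phenol, C1' dioxolane, C5 benzyl ether and TBS ethers on C4 and C4' | Cc1cc(OCc5ccccc5)c2c(c1)C(=O)C[C@H](c3c(C)cc6c(c3O)C4(OCCO4)CC[C@H]6O[Si](C)(C)C(C)(C)C)[C@@H]2O[Si](C)(C)C(C)(C)C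
A3 | alternative 2 | (R)-2-bromo-4-[(tert-butyldimethylsilyl)oxy]cyclohex-2-en-1-one | O=C1CC[C@@H](O[Si](C)(C)C(C)(C)C)C=C1Br
A4 | alternative 2 | 1-methoxy-3-methyl-1-(trimethylsilyloxy)buta-1,3-diene | C=C(C)C=C(OC)O[Si](C)(C)C
A5 | alternative 2 | (R)-4-[(tert-butyldimethylsilyl)oxy]-8-hydroxy-6-methyl-3,4-dihydronaphthalen-1(2H)-one | Cc1cc2c(c(O)c1)C(=O)CC[C@H]2O[Si](C)(C)C(C)(C)C
A6 | alternative 3 | trans-epoxide: 1-{3-(benzyloxy)-5-methyl-2-[3-(8'-allyloxy analogue of ArB)oxiran-2-yl]phenyl}ethan-1-one, C4 configured as in A7 | CC(=O)c1cc(C)cc(OCc2ccccc2)c1[C@H]1O[C@@H]1c1c(C)cc2c(c1OCC=C)C1(OCCO1)CC[C@H]2O[Si](C)(C)C(C)(C)C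
A7 | alternative 3 | target with free C4 hydroxyl and C8' phenol, C5 benzyl ether, C1' dioxolane and C4' TBS ether | Cc1cc(OCc5ccccc5)c2c(c1)C(=O)C[C@H](c1c(C)cc3c(c1O)C6(OCCO6)CC[C@H]3O[Si](C)(C)C(C)(C)C)[C@@H]2O
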